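- The partner is the reagent I watch in this flask. I take one partner per product, so the 1.50 equiv charged on the left-handed substrate covers 75.0 % of both substrates together, which makes it the limiting reagent.

| flask | left-handed substrate | right-handed substrate | partner | precatalyst | remark | time |
|---|---|---|---|---|---|---|
| north-west | 1.4 M | 1.4 M | 1.5 equiv | 0.14 mol% | run made earlier |  |
| south | 1.4 M | 1.4 M | 1.5 equiv | 0.22 mol% | run made earlier |  |
| flask | 1.4 M | 1.4 M | 1.50 equiv | 0.1 mol% |  | 2.5 h |

| run | time / min | left-handed product / % | right-handed product / % | left-handed substrate / % |
|---|---|---|---|---|
| north-west | 8.00 | 6 | 3 | 41 |
| north-west | 15.0 | 13 | 9 | 38 |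
| north-west | 25.0 | 15 | 11 | 31 |
| north-west | 50.0 | 24 | 19 | 25 |
| north-west | 90.0 | 29 | 28 | 17 |
| south | 8.00 | 3 | 4 | 43 |
| south | 25.0 | 20 | 16 | 29 |
| south | 40.0 | 24 | 21 | 20 |
| south | 60.0 | 29 | 30 | 18 |
| south | 90.0 | 31 | 32 | 15 |

(readings scatter by 2 percentage points)

- catalyst is single-handed; left-handed substrate and right-handed substrate are mirror images of each other, charged as a racemate, each of them at the stated concentration
- an excess is the difference of the two amounts in percent of their sum
- an excess is below zero if the other one leads

* excess of left-handed product over right-handed product in the product at 8.0 min
* excess of left-handed product over right-handed product in the product at 2.5 h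
* part of the left-handed substrate and right-handed substrate charged together that has reacted at 2.5 h

- I count the partner's fall in powers of ten and assume that this count grows with loading times time. The south reading at 60.0 min shows 0.671, and scaling it gives this flask 0.762 partner decades, the powers of ten by which its partner has fallen at the end. The north-west reading at 90.0 min, scaled alike, gives 0.738.
- First rung of my ladder: the two readings at 8.0 min lie within the scatter of each other, so I read the left-handed product's lead later. Three readings, north-west at 15.0 min and 25.0 min and south at 25.0 min, average an excess of 14.9 %, which I take as my estimate for 8.0 min.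
- Second rung: the two products stand level within the scatter by 60.0 min in the south run. This flask's loading times time at 2.5 h equals the south run's at 68.2 min, which is later, so I expect an excess of about zero in this flask at 2.5 h.
- Third rung: at the pace I assumed, one partner decade takes this flask 197 min, longer than the run. I therefore expect 17.3 % of the partner left and 62.0 % conversion.
- The forecast, a little apart from my numbers, gives 13 %, 3 % and 59 %, on the ground that “the rate scales with catalyst”.
- The flask gives 13.2 %, 0 % and 63.6 %. At 2.50 h it holds 15 % of its partner against 45 % of its right-handed substrate. That partner amounts to 0.824 decades, where I reckoned 0.762.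

    partner + catalyst + left-handed substrate → catalyst + left-handed product (k = 2.50 /M²/s)
    left-handed product ⇌ right-handed product (k = 0.00120 /s)
    partner + precatalyst → catalyst + spent reagent (k = 2.00 × 10⁻⁴ /M/s)
    catalyst ⇌ dormant form (K = 13.0, k = 0.0110 /s)
    partner + catalyst + right-handed substrate → catalyst + right-handed product (k = 1.60 /M²/s)

- The neighbour with 0.900 equiv of partner keeps the loading and the time, so I give it the same 0.762 decades, which means 17.3 % of its partner left and 37.2 % conversion. Computed, it reaches 38.9 % with 13 % of its partner left.

The earlier runs and the new flask come from a simulation with constants of no real substance; the scatter is artificial.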